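The route is built on one disconnection: the lactone bond C12–C11, between the carbonyl carbon and the α-carbon that carries CH2OAc. The key step exploits the fact that C7=C11–C13–OAc of the butenolide ring (O6, C12, C11, C7, C6) is a masked allene: a ten-membered α-allenol with an exocyclic vinylidene (C7=C11=C13H2) beside the free C6 hydroxyl is carbonylated under oxidative palladium catalysis. CO is bound to O6, the alkoxycarbonyl carbon adds to the central allene carbon C11 to close the butenolide, and acetate captures the allylpalladium at C13. The allenol comes from a chromium-mediated propargyl–aldehyde macrocyclisation of a methyl geranate-derived chain; angeloylation and double epoxidation finish the synthesis.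

Key step: step 10

Remark: ring compounds are numbered as germacranes (C1–C10 in the ring, C11–C13 the unit on C7, C14 and C15 the methyls on C10 and C4); the acetal carbon of the tetrahydropyranyl group in 5–8 is an inconsequential mixture of epimers and is written without configuration.

Step 1
Reactants: 1 methyl (2E)-3,7-dimethylocta-2,6-dienoate (methyl geranate)
Product: 2 methyl (2E,6E)-8-hydroxy-3,7-dimethylocta-2,6-dienoate
Conditions: SeO2 (0.3 equiv), tBuOOH (3 equiv), salicylic acid (0.1 equiv), CH2Cl2, 0 → 25 °C
Reagents that add atoms: selenium dioxide, O=[Se]=O (catalytic oxygen carrier); tert-butyl hydroperoxide, CC(C)(C)OO (terminal oxygen source)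
Why: The catalytic SeO2/tBuOOH allylic oxidation (ene reaction, then [2,3]-sigmatropic shift) attacks the electron-rich terminal alkene rather than the ester-deactivated C2=C3 bond and oxidises its E-methyl group, which fixes the 6E geometry without creating a stereocentre.

Step 2
Reactants: 2 methyl (2E,6E)-8-hydroxy-3,7-dimethylocta-2,6-dienoate
Product: 3 methyl (2E,6E)-8-bromo-3,7-dimethylocta-2,6-dienoate
Conditions: CBr4 (1.2 equiv), PPh3 (1.3 equiv), CH2Cl2, 0 °C
Reagents that add atoms: carbon tetrabromide, BrC(Br)(Br)Br
Why: The Appel reaction converts the primary allylic alcohol into the bromide by SN2 displacement of the oxyphosphonium ion under neutral conditions, without allylic transposition or loss of alkene geometry.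

Step 3
Reactants: 3 methyl (2E,6E)-8-bromo-3,7-dimethylocta-2,6-dienoate
Product: 4 methyl (2E,6E)-3,7-dimethyl-9-oxonona-2,6-dienoate
Conditions: CO (3 atm), Bu3SnH (1.1 equiv, syringe pump), Pd(PPh3)4 (4 mol %), THF, 50 °C
Reagents that add atoms: carbon monoxide, [C-]#[O+]
Why: In this palladium-catalysed reductive carbonylation (Stille formylation), zerovalent palladium ionises the allylic bromide, CO inserts at the less substituted allyl terminus with retention of the E geometry and the tin hydride reduces the acylpalladium to the β,γ-unsaturated aldehyde, while the conjugated ester is inert.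

Step 4
Reactants: 4 methyl (2E,6E)-3,7-dimethyl-9-oxonona-2,6-dienoate; 5 2-(prop-2-yn-1-yloxy)oxane (tetrahydropyranyl propargyl ether)
Product: 7 methyl (2E,6E,9S)-9-hydroxy-3,7-dimethyl-12-(oxan-2-yloxy)dodeca-2,6-dien-10-ynoate, via methylzinc acetylide 6 (not isolated)
Conditions: 5 (3 equiv), Me2Zn (3 equiv), (R,R)-ProPhenol (20 mol %), Ph3PO (40 mol %), toluene, 0 °C, slow addition of 4
Reagents that add atoms: none
Why: In the dinuclear zinc–ProPhenol enantioselective alkynylation, the alkynylzinc 6 should be delivered to the Re face of the aldehyde inside the chiral dizinc pocket (ligand hand chosen by analogy with its published alkynylations, to be confirmed by Mosher analysis), which sets the 9S carbinol (C8 of the target), and the weakly basic zinc reagents should leave the β,γ-alkene unconjugated.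

Step 5
Reactants: 7 methyl (2E,6E,9S)-9-hydroxy-3,7-dimethyl-12-(oxan-2-yloxy)dodeca-2,6-dien-10-ynoate
Product: 8 methyl (2E,6E,9S)-9-[(tert-butyldimethylsilyl)oxy]-3,7-dimethyl-12-(oxan-2-yloxy)dodeca-2,6-dien-10-ynoate
Conditions: TBSCl (1.5 equiv), imidazole (3 equiv), DMF, 25 °C
Reagents that add atoms: tert-butyldimethylsilyl chloride, CC(C)(C)[Si](C)(C)Cl
Why: Imidazole-promoted silylation of the secondary propargylic alcohol is non-acidic, so the tetrahydropyranyl acetal survives, and the silyl ether later blocks the C8 oxygen from competing in the lactonisation.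

Step 6
Reactants: 8 methyl (2E,6E,9S)-9-[(tert-butyldimethylsilyl)oxy]-3,7-dimethyl-12-(oxan-2-yloxy)dodeca-2,6-dien-10-ynoate
Product: 9 methyl (2E,6E,9S)-12-bromo-9-[(tert-butyldimethylsilyl)oxy]-3,7-dimethyldodeca-2,6-dien-10-ynoate
Conditions: CBr4 (1.3 equiv), PPh3 (2.6 equiv), CH2Cl2, 25 °C
Reagents that add atoms: carbon tetrabromide, BrC(Br)(Br)Br
Why: In this direct Appel-type conversion of a tetrahydropyranyl ether, the bromophosphonium ion activates the acetal oxygen, the tetrahydropyranyl cation leaves as dihydropyran and bromide displaces the primary propargylic oxyphosphonium group, while the secondary silyl ether and the ester are untouched.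

Step 7
Reactants: 9 methyl (2E,6E,9S)-12-bromo-9-[(tert-butyldimethylsilyl)oxy]-3,7-dimethyldodeca-2,6-dien-10-ynoate
Product: 10 (2E,6E,9S)-12-bromo-9-[(tert-butyldimethylsilyl)oxy]-3,7-dimethyldodeca-2,6-dien-10-yn-1-ol
Conditions: iBu2AlH (2.3 equiv), CH2Cl2, −78 °C; Rochelle salt work-up
Reagents that add atoms: none
Why: Diisobutylaluminium hydride reduces the conjugated methyl ester to the allylic alcohol by 1,2-hydride delivery at low temperature, where the propargylic bromide, the alkyne and the silyl ether are not attacked.

Step 8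
Reactants: 10 (2E,6E,9S)-12-bromo-9-[(tert-butyldimethylsilyl)oxy]-3,7-dimethyldodeca-2,6-dien-10-yn-1-ol
Product: 11 (2E,6E,9S)-12-bromo-9-[(tert-butyldimethylsilyl)oxy]-3,7-dimethyldodeca-2,6-dien-10-ynal
Conditions: activated MnO2 (15 equiv), CH2Cl2, 25 °C
Reagents that add atoms: none
Why: Activated MnO2 oxidises the primary allylic alcohol to the (E)-enal selectively and neutrally, and it is used here because phosphine/CBr4 chemistry after aldehyde formation would give a dibromoalkene.

Step 9
Reactants: 11 (2E,6E,9S)-12-bromo-9-[(tert-butyldimethylsilyl)oxy]-3,7-dimethyldodeca-2,6-dien-10-ynal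
Product: 13 (1R,3S,5E,9E)-3-[(tert-butyldimethylsilyl)oxy]-2-ethenylidene-5,9-dimethylcyclodeca-5,9-dien-1-ol (germacrane numbering 6R,8S), via propargylchromium dichloride 12 (not isolated)
Conditions: CrCl2 (10 equiv), THF, 25 °C, syringe-pump addition of 11 (final 2 mM)
Reagents that add atoms: none
Why: In this propargyl version of the Nozaki–Hiyama reaction, CrCl2 reduces the propargylic bromide to a propargylchromium species of trivalent chromium (12) that adds to the aldehyde through its γ-carbon (SE2′), which closes the ten-membered ring by the C6–C7 bond and turns the alkyne into the exocyclic vinylidene, while the C8 stereocentre should set C6 through a crown-shaped transition state with the silyloxy group and the chromium-bound aldehyde oxygen both pseudo-equatorial (6,8-syn, 6R).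

Step 10
Reactants: 13 (1R,3S,5E,9E)-3-[(tert-butyldimethylsilyl)oxy]-2-ethenylidene-5,9-dimethylcyclodeca-5,9-dien-1-ol
Product: 16 (1(10)E,4E,6R,8S)-13-acetoxy-8-[(tert-butyldimethylsilyl)oxy]germacra-1(10),4,7(11)-trien-12,6-olide, via alkoxycarbonylpalladium acetate 14 (not isolated), via allylpalladium acetate 15 (not isolated)
Conditions: Pd(OAc)2 (10 mol %), 1,4-benzoquinone (1.5 equiv), NaOAc (2 equiv), AcOH (5 equiv), CO (1 atm), THF, 25 °C
Reagents that add atoms: carbon monoxide, [C-]#[O+]; acetic acid, CC(=O)O
Why: Proposed new method: divalent palladium and CO convert the C6 hydroxyl into the alkoxycarbonylpalladium acetate 14, whose acyl carbon C12 adds syn across the distal C11=C13 π-bond of the vinylidene, bonding to the central allene carbon C11 and leaving palladium on C13 as the σ/π-allyl complex 15 spanning C7–C11–C13; acetate then attacks the unhindered C13 terminus and releases the conjugated butenolide and zerovalent palladium, which benzoquinone reoxidises. The closest known reaction types are the PdCl2/CuCl2 chlorocyclocarbonylation of 2,3-allenols to 3-(chloromethyl)butenolides and the divalent palladium/benzoquinone 1,2-oxidation of allenes, so only the acetate termination under benzoquinone turnover is new. The butenolide (O6, C12, C11, C7, C6) closes in a 5-exo-trig mode with respect to the C11=C13 bond, the mode the geometry imposes because the in-plane p orbital of C11 belongs to that bond. No stereocentre is formed, and C6 keeps its configuration because only its O–H bond reacts. The step needs site selectivity for O6 (secured by the silyl ether on the C8 oxygen, so the 12,8-lactone cannot form), chemoselectivity for alkoxycarbonylation over 5-endo oxypalladation or diene complexation (favoured by CO-saturated palladium and acetate base) and regioselectivity for acetate attack at primary C13 rather than fully substituted C7 (steric and conjugative preference).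

Step 11
Reactants: 16 (1(10)E,4E,6R,8S)-13-acetoxy-8-[(tert-butyldimethylsilyl)oxy]germacra-1(10),4,7(11)-trien-12,6-olide
Product: 17 (1(10)E,4E,6R,8S)-13-acetoxy-8-hydroxygermacra-1(10),4,7(11)-trien-12,6-olide
Conditions: HF·pyridine, pyridine, THF, 0 → 25 °C
Reagents that add atoms: none
Why: Pyridine-buffered HF cleaves the secondary silyl ether through the strong Si–F bond and avoids the basic fluoride conditions that could eliminate the allylic acetate of the butenolide.

Step 12
Reactants: 17 (1(10)E,4E,6R,8S)-13-acetoxy-8-hydroxygermacra-1(10),4,7(11)-trien-12,6-olide; 18 angelic acid, (2Z)-2-methylbut-2-enoic acid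
Product: 20 (1(10)E,4E,6R,8S)-13-acetoxy-8-angeloyloxygermacra-1(10),4,7(11)-trien-12,6-olide, via angeloyl mixed anhydride 19 (not isolated)
Conditions: 18 (3 equiv), 2,4,6-trichlorobenzoyl chloride (3 equiv), Et3N (3.1 equiv), toluene, 25 °C; then 17, 60 °C
Reagents that add atoms: none
Why: The Yamaguchi esterification through mixed anhydride 19 acylates the hindered secondary alcohol with retention at C8, and leaving out a nucleophilic catalyst should keep the Z geometry of the angelate (no isomerisation to tiglate).

Step 13
Reactants: 20 (1(10)E,4E,6R,8S)-13-acetoxy-8-angeloyloxygermacra-1(10),4,7(11)-trien-12,6-olide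
Product: 21 (1R,4R,5R,6S,8S,10R)-13-acetoxy-8-angeloyloxy-1,10:4,5-diepoxygermacr-7(11)-en-12,6-olide (1β,10α;4α,5β-diepoxide, 6α-lactone, 8α-ester; the target)
Conditions: mCPBA (2.3 equiv), NaHCO3, CH2Cl2, 0 °C
Reagents that add atoms: 3-chloroperbenzoic acid, OOC(=O)c1cccc(Cl)c1
Why: In this Prilezhaev epoxidation the peracid should attack only the two electron-rich trisubstituted ring alkenes (the butenolide and angelate alkenes are electron-poor), each stereospecifically from its outer face in the crown conformation of the (E,E)-cyclodecadiene held by the lactone, which gives the (1R,10R) and (4R,5R) trans-epoxides, with bicarbonate suppressing acid-induced transannular cyclisation.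

Compound list
1 | methyl (2E)-3,7-dimethylocta-2,6-dienoate (methyl geranate) | COC(=O)/C=C(\C)CCC=C(C)C | starting material
2 | methyl (2E,6E)-8-hydroxy-3,7-dimethylocta-2,6-dienoate | COC(=O)/C=C(\C)CC/C=C(\C)CO | intermediate
3 | methyl (2E,6E)-8-bromo-3,7-dimethylocta-2,6-dienoate | COC(=O)/C=C(\C)CC/C=C(\C)CBr | intermediate
4 | methyl (2E,6E)-3,7-dimethyl-9-oxonona-2,6-dienoate | COC(=O)/C=C(\C)CC/C=C(\C)CC=O | intermediate
5 | 2-(prop-2-yn-1-yloxy)oxane (tetrahydropyranyl propargyl ether, racemic) | C#CCOC1CCCCO1 | starting material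
6 | methyl[3-(oxan-2-yloxy)prop-1-yn-1-yl]zinc (methylzinc acetylide of 5) | C[Zn]C#CCOC1CCCCO1 | intermediate
7 | methyl (2E,6E,9S)-9-hydroxy-3,7-dimethyl-12-(oxan-2-yloxy)dodeca-2,6-dien-10-ynoate | COC(=O)/C=C(\C)CC/C=C(\C)C[C@H](O)C#CCOC1CCCCO1 | intermediate
8 | methyl (2E,6E,9S)-9-[(tert-butyldimethylsilyl)oxy]-3,7-dimethyl-12-(oxan-2-yloxy)dodeca-2,6-dien-10-ynoate | COC(=O)/C=C(\C)CC/C=C(\C)C[C@H](O[Si](C)(C)C(C)(C)C)C#CCOC1CCCCO1 | intermediate
9 | methyl (2E,6E,9S)-12-bromo-9-[(tert-butyldimethylsilyl)oxy]-3,7-dimethyldodeca-2,6-dien-10-ynoate | COC(=O)/C=C(\C)CC/C=C(\C)C[C@H](O[Si](C)(C)C(C)(C)C)C#CCBr | intermediate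
10 | (2E,6E,9S)-12-bromo-9-[(tert-butyldimethylsilyl)oxy]-3,7-dimethyldodeca-2,6-dien-10-yn-1-ol | OC/C=C(\C)CC/C=C(\C)C[C@H](O[Si](C)(C)C(C)(C)C)C#CCBr | intermediate
11 | (2E,6E,9S)-12-bromo-9-[(tert-butyldimethylsilyl)oxy]-3,7-dimethyldodeca-2,6-dien-10-ynal | O=C/C=C(\C)CC/C=C(\C)C[C@H](O[Si](C)(C)C(C)(C)C)C#CCBr | intermediate
12 | propargylchromium dichloride from 11 (CrCl2 in place of Br on the propargylic carbon, 9S) | O=C/C=C(\C)CC/C=C(\C)C[C@H](O[Si](C)(C)C(C)(C)C)C#CC[Cr](Cl)Cl | intermediate
13 | (1R,3S,5E,9E)-3-[(tert-butyldimethylsilyl)oxy]-2-ethenylidene-5,9-dimethylcyclodeca-5,9-dien-1-ol (germacrane numbering 6R,8S; 6-OH and 8-OTBS syn) | CC(C)(C)[Si](C)(C)O[C@H]1C/C(C)=C/CC/C(C)=C/[C@@H](O)C1=C=C | intermediate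
14 | alkoxycarbonylpalladium acetate of 13 (O6–C(=O)–Pd–OAc) | CC(C)(C)[Si](C)(C)O[C@H]1C/C(C)=C/CC/C(C)=C/[C@@H](OC(=O)[Pd]OC(C)=O)C1=C=C | intermediate
15 | allylpalladium acetate (closed butenolide, palladium on C13, drawn as the σ-form) | CC(C)(C)[Si](C)(C)O[C@H]1C/C(C)=C/CC/C(C)=C/[C@H]2OC(=O)C(C[Pd]OC(C)=O)=C12 | intermediate
16 | (1(10)E,4E,6R,8S)-13-acetoxy-8-[(tert-butyldimethylsilyl)oxy]germacra-1(10),4,7(11)-trien-12,6-olide | CC(C)(C)[Si](C)(C)O[C@H]1C/C(C)=C/CC/C(C)=C/[C@H]2OC(=O)C(COC(C)=O)=C12 | intermediate
17 | (1(10)E,4E,6R,8S)-13-acetoxy-8-hydroxygermacra-1(10),4,7(11)-trien-12,6-olide | O[C@H]1C/C(C)=C/CC/C(C)=C/[C@H]2OC(=O)C(COC(C)=O)=C12 | intermediate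
18 | angelic acid, (2Z)-2-methylbut-2-enoic acid | C/C=C(/C)C(=O)O | starting material
19 | angelic 2,4,6-trichlorobenzoic anhydride | C/C=C(/C)C(=O)OC(=O)c1c(Cl)cc(Cl)cc1Cl | intermediate
20 | (1(10)E,4E,6R,8S)-13-acetoxy-8-angeloyloxygermacra-1(10),4,7(11)-trien-12,6-olide | C/C=C(/C)C(=O)O[C@H]1C/C(C)=C/CC/C(C)=C/[C@H]2OC(=O)C(COC(C)=O)=C12 | intermediate
21 | (1R,4R,5R,6S,8S,10R)-13-acetoxy-8-angeloyloxy-1,10:4,5-diepoxygermacr-7(11)-en-12,6-olide (CNP0251711.2) | C/C=C(/C)C(=O)O[C@H]1C[C@@]2(C)O[C@@H]2CC[C@@]2(C)O[C@@H]2[C@H]2OC(=O)C(COC(C)=O)=C12 | target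

Total step count: 13. Longest linear sequence: 13 steps (1 → 21); 5 and 18 are commercial and enter directly.

Steps most likely to fail

1. Step 10 (proposed new method). The divalent palladium may instead drive 5-endo oxypalladation of the allene by the free hydroxyl or complex the 1,5-diene and start a transannular cyclisation, and the allylpalladium may lose a β-hydrogen before acetate captures it. The fallback uses known chemistry and still closes the ring at C12–C11. It sets out from 13: the established chlorocyclocarbonylation of 2,3-allenols (PdCl2 5 mol %, CuCl2 3 equiv, CO 1 atm, THF, 25 °C) should give the 13-chloro butenolide F1. SN2 displacement of its primary allylic chloride with CsOAc in DMF at 25 °C then gives 16, where the route is rejoined.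

2. Step 9. The ring closure may show poor facial selectivity at the aldehyde (C6 epimers), the allenyl tautomer of the organochromium may lose the silyloxy group by β-elimination, and intermolecular coupling may compete. The fallback moves control of C6 from the ring closure to a reagent. It sets out from 13 as obtained together with its C6 epimer: oxidation with Dess–Martin periodinane (NaHCO3, CH2Cl2, 0 °C) gives the allenyl ketone F2. Reduction with (S)-Me-CBS oxazaborolidine and catecholborane (toluene, −78 °C; the α-branched allenyl carbon acts as the large group) should return 13 with the 6R configuration.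

3. Step 4. The β,γ-unsaturated aldehyde may isomerise into conjugation under the zinc alkoxide conditions, and the enantioselectivity for an unbranched aliphatic aldehyde may be insufficient. The fallback separates C–C bond formation from stereocontrol. It sets out from 4: addition of the lithium acetylide of 5 (nBuLi, THF, −78 °C) gives the racemic carbinol F3. Dess–Martin oxidation (NaHCO3, CH2Cl2, 0 °C) gives the ynone F4. Noyori asymmetric transfer hydrogenation with RuCl[(S,S)-TsDPEN](p-cymene) in iPrOH at 25 °C then sets the 9S centre and returns 7.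

Further compounds
F1 | step 10 | (1(10)E,4E,6R,8S)-8-[(tert-butyldimethylsilyl)oxy]-13-chlorogermacra-1(10),4,7(11)-trien-12,6-olide | CC(C)(C)[Si](C)(C)O[C@H]1C/C(C)=C/CC/C(C)=C/[C@H]2OC(=O)C(CCl)=C12
F2 | step 9 | (3S,5E,9E)-3-[(tert-butyldimethylsilyl)oxy]-2-ethenylidene-5,9-dimethylcyclodeca-5,9-dien-1-one | CC(C)(C)[Si](C)(C)O[C@H]1C/C(C)=C/CC/C(C)=C/C(=O)C1=C=C
F3 | step 4 | methyl (2E,6E)-9-hydroxy-3,7-dimethyl-12-(oxan-2-yloxy)dodeca-2,6-dien-10-ynoate, racemic at C9 | COC(=O)/C=C(\C)CC/C=C(\C)CC(O)C#CCOC1CCCCO1
F4 | step 4 | methyl (2E,6E)-3,7-dimethyl-9-oxo-12-(oxan-2-yloxy)dodeca-2,6-dien-10-ynoate | COC(=O)/C=C(\C)CC/C=C(\C)CC(=O)C#CCOC1CCCCO1
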